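At 30 h the green flask stands long past its last reading, so what matters is how a plateau behaves.

the same everywhere: X 0.10 M

| run | Z | remark | time | volume of the second phase over the first |
|---|---|---|---|---|
| green | 4 equiv | the very flask that is asked about, followed so far |  |  |
| blue | 8 equiv | run made earlier |  |  |
| flask | 4.00 equiv |  | 30 h | 0.50 |

| run | time / h | G / % | D / % |
|---|---|---|---|
| green | 0.200 | 31.7 | 2.6 |
| green | 0.667 | 74.2 | 25.1 |
| green | 1.00 | 82.7 | 40.0 |
| green | 1.50 | 85.3 | 54.2 |
| green | 2.50 | 91.1 | 72.3 |
| blue | 2.00 | 94.9 | 71.7 |
| blue | 5.00 | 95.5 | 91.3 |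
| blue | 10.0 | 95.5 | 91.3 |
| blue | 15.0 | 95.3 | 90.3 |
| blue | 20.0 | 94.0 | 89.3 |

(each reading ± 1 percentage point)

- the G and Q and D together standing at 30 h, as a percentage of the X charged
- concentration of G in solution at 30 h, in percent of saturation

- what is said of G includes Q and D
- in the second phase: Z, Q; everything else is in the first
- charges count per volume of the first phase; a concentration in a rate is the amount of a species over the volume of its own phase; every rate counts per litre of the first phase
- D is a solid; its amount is given per volume of the solution
- the earlier runs hold the two phases in the same ratio of volumes as the flask asked about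

The zero of my scale is a plateau that stays flat. In blue, G minus D, the dissolved stock, reads 4.2 percentage points at 5.00 h and 4.7 points at 20.0 h, level within the scatter, with more D than that. So I expect a constant (pseudo-zero-order) loss per litre while crystals stand. Read in blue between 10.0 h and 20.0 h, and rough because it rests on two readings, that loss per hour is r = 0.150 mM h⁻¹, the drain.

The green flask has the same charge of X, so there are two extremes:

no further drain after the reading in blue: y = 95.5%

drain from the start: y = 91.0%

The flask lies between them, because the plateau value was read at 10.0 h. Running the drain from there, I commit to: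

y = 92.5%

The forecast gives 92.5% and 98%, from another plateau and a smaller slope: “so solution stays essentially saturated, slightly under because D is feeding the loss”.

The flask gives 91.2% and 95.9%, both within the margins.

    G → L (k = 2.65 × 10⁻⁵ s⁻¹)
    D ⇌ G, rate k2*(cs2 - [G]) while solid is left; crystals form when [G] > cs2 (solubility = 1.40 mM, k = 6.22 × 10⁻⁴ s⁻¹)
    G ⇌ Q, rate k3*([G] - [Q]/K3) per volume of the first phase (partition coefficient = 2.60, kL = 0.00207 s⁻¹)
    E ⇌ Z, rate k4*([E] - [Z]/K4) per volume of the first phase (partition coefficient = 0.850, kL = 3.46 × 10⁻⁴ s⁻¹)
    X + E ⇌ G (K = 5.90 M⁻¹, k = 0.00894 M⁻¹ s⁻¹)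

In the flask, dissolved G passes into L with a half-life of 7.3 h, shorter than the 30 h of the run, while D still stands at 88.1%. From 15.0 h to 30 h the total of G, Q and D in the flask falls by 0.128 mM h⁻¹, against the drain of 0.150 mM h⁻¹ read in blue. In a neighbour flask, the same recipe with 0.040 M of X and D at 72.6%, that drain over 30 h comes to 11.2% of the smaller charge, and this neighbour holds 13.1% as L.

All runs are calculated from invented constants.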